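**Retrosynthetic overview**
1. Target 22 ⇐ tris-MOM ether 20 by global MOM cleavage with a silyl triflate, without protic acid or base.
2. 20 ⇐ phenol-enone 18: ring C is the only ring made, closed last through its O1–C2 bond by a catalytic enantioselective 6-endo oxa-Michael addition whose terminating protonation sets C3 (S).
3. 18 ⇐ carbinol 17 (MnO2) ⇐ ring A aldehyde 7 + α-aryl vinyllithium 15 from ring B ketone hydrazone 14 (C4–C3 bond).
4. 7 ⇐ 2,4,6-trihydroxybenzaldehyde: bis-MOM, O-prenylation, para-Claisen–Cope (puts the prenyl group between the two MOM ethers and frees the one phenol that becomes O1).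
5. 14 ⇐ 2,4-dihydroxyacetophenone: C3 iodination, MOM/methyl differentiation, Suzuki coupling with (E)-alkenyl boronate 12, hydrazone formation.

Assumption: boronate 12 is bought (otherwise one step from 3-methylbut-1-yne and pinacolborane); the pseudo-enantiomer of the step 10 catalyst that gives the 3S ketone is assigned from the first run.

**Route**

Step 1
Reactants: 1 2,4,6-trihydroxybenzaldehyde
Product: 2 2-hydroxy-4,6-bis(methoxymethoxy)benzaldehyde
Conditions: MOMCl (2.1 equiv), i-Pr2NEt (2.5 equiv), CH2Cl2, 0 °C → rt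
Reagents that add atoms: chloromethyl methyl ether (MOMCl), COCCl
Why: Chemoselective Williamson-type O-alkylation, in which the para-OH and one ortho-OH react while the remaining ortho-OH is deactivated by its hydrogen bond to the formyl group.

Step 2
Reactants: 2 2-hydroxy-4,6-bis(methoxymethoxy)benzaldehyde; 3 1-bromo-3-methylbut-2-ene (prenyl bromide)
Product: 4 2,4-bis(methoxymethoxy)-6-[(3-methylbut-2-en-1-yl)oxy]benzaldehyde
Conditions: K2CO3, acetone, reflux
Reagents that add atoms: none
Why: Williamson etherification of the only free phenol with a reactive allylic bromide; MOM ethers and the aldehyde are inert to K2CO3.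

Step 3
Reactants: 4 2,4-bis(methoxymethoxy)-6-[(3-methylbut-2-en-1-yl)oxy]benzaldehyde
Product: 7 6-hydroxy-2,4-bis(methoxymethoxy)-3-(3-methylbut-2-en-1-yl)benzaldehyde, via ortho-dienone 5 (not isolated), via para-dienone 6 (not isolated)
Conditions: PhNEt2, 200 °C, sealed tube, Ar, 2 h
Reagents that add atoms: none
Why: Aromatic para-Claisen (Claisen–Cope) rearrangement, in which the [3,3] shift to the free ortho carbon gives the congested 1,1-dimethylallyl dienone 5, which undergoes a Cope shift to the para carbon between the two MOM ethers before enolising, as established for prenyl ethers of bis-MOM acylphloroglucinols.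

Step 4
Reactants: 8 1-(2,4-dihydroxyphenyl)ethanone
Product: 9 1-(2,4-dihydroxy-3-iodophenyl)ethanone
Conditions: I2 (0.4 equiv), HIO3 (0.2 equiv), EtOH/H2O, 40 °C
Reagents that add atoms: iodine, II; iodic acid, O[I](=O)=O
Why: Electrophilic aromatic iodination, directed to C3 between the two hydroxyl groups by the bond fixation of the chelated 2-hydroxyaryl ketone.

Step 5
Reactants: 9 1-(2,4-dihydroxy-3-iodophenyl)ethanone
Product: 11 1-[3-iodo-2-methoxy-4-(methoxymethoxy)phenyl]ethanone, via mono-MOM ether 10 (not isolated)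
Conditions: MOMCl (1.05 equiv), K2CO3 (4 equiv), acetone, 0 °C → rt; then Me2SO4 (2 equiv), reflux
Reagents that add atoms: chloromethyl methyl ether (MOMCl), COCCl; dimethyl sulfate, COS(=O)(=O)OC
Why: Sequential Williamson etherification in one pot, the non-chelated 4-OH reacting at room temperature and the chelated, hindered 2-OH only with dimethyl sulfate at reflux.

Step 6
Reactants: 11 1-[3-iodo-2-methoxy-4-(methoxymethoxy)phenyl]ethanone; 12 (E)-4,4,5,5-tetramethyl-2-(3-methylbut-1-en-1-yl)-1,3,2-dioxaborolane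
Product: 13 1-{2-methoxy-4-(methoxymethoxy)-3-[(E)-3-methylbut-1-en-1-yl]phenyl}ethanone
Conditions: Pd(OAc)2 (3 mol%), SPhos (6 mol%), K3PO4, toluene/H2O (10:1), 80 °C
Reagents that add atoms: none
Why: Suzuki–Miyaura coupling with retention of the (E)-alkene geometry; the bulky biaryl phosphine handles the doubly ortho-substituted iodide.

Step 7
Reactants: 13 1-{2-methoxy-4-(methoxymethoxy)-3-[(E)-3-methylbut-1-en-1-yl]phenyl}ethanone
Product: 14 N′-[(1E)-1-{2-methoxy-4-(methoxymethoxy)-3-[(E)-3-methylbut-1-en-1-yl]phenyl}ethylidene]-2,4,6-tri(propan-2-yl)benzenesulfonohydrazide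
Conditions: 2,4,6-i-Pr3C6H2SO2NHNH2 (1.05 equiv), PPTS (5 mol%), THF/MeOH, rt
Reagents that add atoms: 2,4,6-triisopropylbenzenesulfonohydrazide, CC(C)c1cc(C(C)C)c(S(=O)(=O)NN)c(C(C)C)c1
Why: Hydrazone condensation of a methyl ketone under mild acid catalysis that leaves the MOM ether intact.

Step 8
Reactants: 14 the trisylhydrazone of ketone 13; 7 6-hydroxy-2,4-bis(methoxymethoxy)-3-(3-methylbut-2-en-1-yl)benzaldehyde
Product: 17 2-(1-hydroxy-2-{2-methoxy-4-(methoxymethoxy)-3-[(E)-3-methylbut-1-en-1-yl]phenyl}prop-2-en-1-yl)-3,5-bis(methoxymethoxy)-4-(3-methylbut-2-en-1-yl)phenol (racemic), via aryl vinyllithium 15 (not isolated), via sodium phenoxide 16 (not isolated)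
Conditions: 14 (1.4 equiv), n-BuLi (2.05 equiv per 14), THF, –78 → 0 °C; then 16 (from 7, NaH, THF, 0 °C), –78 → –20 °C; aq. NH4Cl
Reagents that add atoms: none
Why: Shapiro reaction (hydrazone dianion, loss of sulfinate and N2) gives the α-aryl vinyllithium, which adds 1,2 to the formyl group of the pre-formed phenoxide; the racemic carbinol centre is erased in step 9.

Step 9
Reactants: 17 the phenol-carbinol from step 8
Product: 18 1-[6-hydroxy-2,4-bis(methoxymethoxy)-3-(3-methylbut-2-en-1-yl)phenyl]-2-{2-methoxy-4-(methoxymethoxy)-3-[(E)-3-methylbut-1-en-1-yl]phenyl}prop-2-en-1-one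
Conditions: activated MnO2 (15 equiv), CH2Cl2, 0 °C → rt, 1–2 h; Celite filtration
Reagents that add atoms: none
Why: Chemoselective MnO2 oxidation of an allylic, benzylic alcohol under neutral heterogeneous conditions; the phenol becomes hydrogen-bonded to the new carbonyl and, without base, does not add to the enone.

Step 10
Reactants: 18 the phenol-enone from step 9
Product: 20 (3S)-3-{2-methoxy-4-(methoxymethoxy)-3-[(E)-3-methylbut-1-en-1-yl]phenyl}-5,7-bis(methoxymethoxy)-6-(3-methylbut-2-en-1-yl)-2,3-dihydro-4H-chromen-4-one, via catalyst-bound enolate 19 (not isolated)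
Conditions: quinidine- or quinine-derived 9-epi squaramide 3-{[3,5-bis(trifluoromethyl)phenyl]amino}-4-[(6′-methoxycinchonan-9-yl)amino]cyclobut-3-ene-1,2-dione (10 mol%, the pseudo-enantiomer that delivers the 3S ketone), toluene (0.02 M), 4 Å molecular sieves, –30 °C, 36 h; AcOH (0.2 equiv) quench, cold SiO2 plug
Reagents that add atoms: none
Why: Proposed new method: a bifunctional Brønsted base/hydrogen-bond donor catalyses the 6-endo-trig oxa-Michael addition of the single free phenol to the α-aryl enone, the squaramide binding the carbonyl oxygen while the quinuclidine deprotonates the phenol, so that the O1–C2 bond forms and the resulting enolate 19 exists only as a contact ion pair with the chiral ammonium ion, which delivers its proton to one face of C3 and sets the S centre (the product ketone is far too weakly acidic to be re-deprotonated by the tertiary amine at –30 °C, and the uncatalysed reaction of the chelated phenol is slow in cold toluene); the closest known reactions are cinchona squaramide- and thiourea-catalysed intramolecular oxa-Michael additions of phenols to chromans and flavanones, conjugate addition/enantioselective protonation cascades of thiols with α-substituted acrylates, and the racemic amine-mediated closure of α-methylene deoxybenzoins to isoflavanones.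

Step 11
Reactants: 20 the (3S) tris-MOM isoflavanone from step 10
Product: 22 (3S)-5,7-dihydroxy-3-{4-hydroxy-2-methoxy-3-[(E)-3-methylbut-1-en-1-yl]phenyl}-6-(3-methylbut-2-en-1-yl)-2,3-dihydro-4H-chromen-4-one (target), via tris(trimethylsilyl) ether 21 (not isolated)
Conditions: TMSOTf (6 equiv), 2,2′-bipyridyl (9 equiv), CH3CN, 0 °C, 1–2 h; then H2O, aq. NaHCO3, 0 °C
Reagents that add atoms: none
Why: Silyl triflate/bipyridyl cleavage of aryl MOM ethers transfers the methoxymethyl group to bipyridyl and leaves aryl silyl ethers that hydrolyse on work-up, with no free Brønsted acid or base, so the enolisable C3 centre, the prenyl group and the styrenyl group are expected to survive.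

**Compound list**

1 | 2,4,6-trihydroxybenzaldehyde | O=Cc1c(O)cc(O)cc1O | starting material
2 | 2-hydroxy-4,6-bis(methoxymethoxy)benzaldehyde | O=Cc1c(O)cc(OCOC)cc1OCOC | intermediate
3 | 1-bromo-3-methylbut-2-ene (prenyl bromide) | CC(C)=CCBr | starting material
4 | 2,4-bis(methoxymethoxy)-6-[(3-methylbut-2-en-1-yl)oxy]benzaldehyde | O=Cc1c(OCOC)cc(OCOC)cc1OCC=C(C)C | intermediate
5 | ortho-dienone: 2,4-bis(methoxymethoxy)-5-(2-methylbut-3-en-2-yl)-6-oxocyclohexa-1,3-diene-1-carbaldehyde (racemic) | O=CC1=C(OCOC)C=C(OCOC)C(C(C)(C)C=C)C1=O | intermediate (not isolated)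
6 | para-dienone: 2,4-bis(methoxymethoxy)-3-(3-methylbut-2-en-1-yl)-6-oxocyclohexa-1,4-diene-1-carbaldehyde (racemic) | O=CC1=C(OCOC)C(CC=C(C)C)C(OCOC)=CC1=O | intermediate (not isolated)
7 | 6-hydroxy-2,4-bis(methoxymethoxy)-3-(3-methylbut-2-en-1-yl)benzaldehyde | O=Cc1c(O)cc(OCOC)c(CC=C(C)C)c1OCOC | intermediate
8 | 1-(2,4-dihydroxyphenyl)ethanone | CC(=O)c1ccc(O)cc1O | starting material
9 | 1-(2,4-dihydroxy-3-iodophenyl)ethanone | CC(=O)c1ccc(O)c(I)c1O | intermediate
10 | 1-[2-hydroxy-3-iodo-4-(methoxymethoxy)phenyl]ethanone | CC(=O)c1ccc(OCOC)c(I)c1O | intermediate (not isolated)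
11 | 1-[3-iodo-2-methoxy-4-(methoxymethoxy)phenyl]ethanone | CC(=O)c1ccc(OCOC)c(I)c1OC | intermediate
12 | (E)-4,4,5,5-tetramethyl-2-(3-methylbut-1-en-1-yl)-1,3,2-dioxaborolane | CC(C)/C=C/B1OC(C)(C)C(C)(C)O1 | starting material
13 | 1-{2-methoxy-4-(methoxymethoxy)-3-[(E)-3-methylbut-1-en-1-yl]phenyl}ethanone | CC(=O)c1ccc(OCOC)c(/C=C/C(C)C)c1OC | intermediate
14 | N′-[(1E)-1-{2-methoxy-4-(methoxymethoxy)-3-[(E)-3-methylbut-1-en-1-yl]phenyl}ethylidene]-2,4,6-tri(propan-2-yl)benzenesulfonohydrazide | C/C(=N\NS(=O)(=O)c1c(C(C)C)cc(C(C)C)cc1C(C)C)c1ccc(OCOC)c(/C=C/C(C)C)c1OC | intermediate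
15 | (1-{2-methoxy-4-(methoxymethoxy)-3-[(E)-3-methylbut-1-en-1-yl]phenyl}ethenyl)lithium | [Li]C(=C)c1ccc(OCOC)c(/C=C/C(C)C)c1OC | intermediate (not isolated)
16 | sodium 2-formyl-3,5-bis(methoxymethoxy)-4-(3-methylbut-2-en-1-yl)phenolate | [Na+].[O-]c1cc(OCOC)c(CC=C(C)C)c(OCOC)c1C=O | intermediate (not isolated)
17 | 2-(1-hydroxy-2-{2-methoxy-4-(methoxymethoxy)-3-[(E)-3-methylbut-1-en-1-yl]phenyl}prop-2-en-1-yl)-3,5-bis(methoxymethoxy)-4-(3-methylbut-2-en-1-yl)phenol (racemic) | C=C(C(O)c1c(O)cc(OCOC)c(CC=C(C)C)c1OCOC)c1ccc(OCOC)c(/C=C/C(C)C)c1OC | intermediate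
18 | 1-[6-hydroxy-2,4-bis(methoxymethoxy)-3-(3-methylbut-2-en-1-yl)phenyl]-2-{2-methoxy-4-(methoxymethoxy)-3-[(E)-3-methylbut-1-en-1-yl]phenyl}prop-2-en-1-one | C=C(C(=O)c1c(O)cc(OCOC)c(CC=C(C)C)c1OCOC)c1ccc(OCOC)c(/C=C/C(C)C)c1OC | intermediate
19 | catalyst-bound enolate of 20, drawn as the enol 3-{2-methoxy-4-(methoxymethoxy)-3-[(E)-3-methylbut-1-en-1-yl]phenyl}-5,7-bis(methoxymethoxy)-6-(3-methylbut-2-en-1-yl)-2H-chromen-4-ol | COc1c(C2=C(O)c3c(OCOC)c(CC=C(C)C)c(OCOC)cc3OC2)ccc(OCOC)c1/C=C/C(C)C | intermediate (not isolated)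
20 | (3S)-3-{2-methoxy-4-(methoxymethoxy)-3-[(E)-3-methylbut-1-en-1-yl]phenyl}-5,7-bis(methoxymethoxy)-6-(3-methylbut-2-en-1-yl)-2,3-dihydro-4H-chromen-4-one | COc1c([C@H]2COc3cc(OCOC)c(CC=C(C)C)c(OCOC)c3C2=O)ccc(OCOC)c1/C=C/C(C)C | intermediate
21 | (3S)-3-{2-methoxy-3-[(E)-3-methylbut-1-en-1-yl]-4-(trimethylsilyloxy)phenyl}-6-(3-methylbut-2-en-1-yl)-5,7-bis(trimethylsilyloxy)-2,3-dihydro-4H-chromen-4-one | COc1c([C@H]2COc3cc(O[Si](C)(C)C)c(CC=C(C)C)c(O[Si](C)(C)C)c3C2=O)ccc(O[Si](C)(C)C)c1/C=C/C(C)C | intermediate (not isolated)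
22 | (3S)-5,7-dihydroxy-3-{4-hydroxy-2-methoxy-3-[(E)-3-methylbut-1-en-1-yl]phenyl}-6-(3-methylbut-2-en-1-yl)-2,3-dihydro-4H-chromen-4-one | COc1c([C@H]2COc3cc(O)c(CC=C(C)C)c(O)c3C2=O)ccc(O)c1/C=C/C(C)C | target

**Step count and risks**

Total steps: 11 (ring A fragment 3, ring B fragment 4, assembly and endgame 4). Longest linear sequence: 8 steps (8 → 9 → 11 → 13 → 14 → 17 → 18 → 20 → 22).

The three steps most likely to fail:

Step 10 (the proposed enantioselective ring closure). The risk is low enantiomeric excess, through protonation of the enolate by a second substrate phenol or through uncatalysed cyclisation; regiochemistry is not at risk because only one phenol is free. The fallback uses known chemistry, sets out from 18 and comes back at 20. Et3N (20 mol%, CH2Cl2, rt) closes ring C without stereocontrol to the racemic 3-{2-methoxy-4-(methoxymethoxy)-3-[(E)-3-methylbut-1-en-1-yl]phenyl}-5,7-bis(methoxymethoxy)-6-(3-methylbut-2-en-1-yl)chroman-4-one F2. Deprotonation with NaN(SiMe3)2 and O-acylation with allyl chloroformate (THF, –78 °C) gives the allyl enol carbonate, allyl 3-aryl-5,7-bis(methoxymethoxy)-6-prenyl-2H-chromen-4-yl carbonate F3. Palladium-catalysed decarboxylative asymmetric protonation (Pd2(dba)3, (CF3)3-t-BuPHOX of the required handedness, Meldrum's acid, 1,4-dioxane, rt to 40 °C) then returns 20; this reaction is established for isoflavanone enolates and works best with ortho-substituted 3-aryl groups such as this one.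

Step 8 (fragment coupling). The risks are side reactions of the hydrazone dianion, sluggish addition to the electron-rich phenoxide aldehyde, and the acid sensitivity of the ortho-hydroxybenzylic carbinol 17. The fallback sets out from 13 and 7 and comes back at 17. Ketone 13 is converted with KN(SiMe3)2 and PhNTf2 (THF, –78 °C) into the enol triflate 1-{2-methoxy-4-(methoxymethoxy)-3-[(E)-3-methylbut-1-en-1-yl]phenyl}ethenyl trifluoromethanesulfonate F1. F1 is coupled with the unprotected aldehyde 7 under Nozaki–Hiyama–Kishi conditions (CrCl2, 2 mol% NiCl2, DMF, rt; aq. NaHCO3 work-up) to give 17. The vinylchromium nucleophile needs no strong base, leaves the phenol protonated so the aldehyde stays more electrophilic, and is inert to MOM ethers.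

Step 11 (global deprotection next to an enolisable stereocentre). The risks are erosion of ee, silyl enol ether formation, or incomplete cleavage of the hindered 5-O-MOM group. The fallback sets out from 20 and comes back at 22; it gives up the stereocentre during deprotection and re-sets it at the very end under neutral conditions. HCl in MeOH/THF (40 °C) removes the three MOM groups without regard to ee and gives the racemised triphenol 5,7-dihydroxy-3-{4-hydroxy-2-methoxy-3-[(E)-3-methylbut-1-en-1-yl]phenyl}-6-(3-methylbut-2-en-1-yl)chroman-4-one F4. Allyl chloroformate with pyridine/DMAP, then NaN(SiMe3)2 and more allyl chloroformate (THF, –78 °C), gives the tetrakis(allyl carbonate), the 4-enol allyl carbonate of F4 bearing allyl carbonates on O5, O7 and O4′, F5. Pd2(dba)3, (CF3)3-t-BuPHOX (the enantiomer that leads to 3S) and Meldrum's acid (6 equiv, 1,4-dioxane, rt to 40 °C) then remove the three aryl allyl carbonates and carry out the decarboxylative asymmetric protonation of the enol carbonate in one operation, delivering 22 directly.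

**Further compounds**

F1 | step 8 | 1-{2-methoxy-4-(methoxymethoxy)-3-[(E)-3-methylbut-1-en-1-yl]phenyl}ethenyl trifluoromethanesulfonate | C=C(OS(=O)(=O)C(F)(F)F)c1ccc(OCOC)c(/C=C/C(C)C)c1OC
F2 | step 10 | racemic 3-{2-methoxy-4-(methoxymethoxy)-3-[(E)-3-methylbut-1-en-1-yl]phenyl}-5,7-bis(methoxymethoxy)-6-(3-methylbut-2-en-1-yl)chroman-4-one | COc1c(C2COc3cc(OCOC)c(CC=C(C)C)c(OCOC)c3C2=O)ccc(OCOC)c1/C=C/C(C)C
F3 | step 10 | allyl 3-{2-methoxy-4-(methoxymethoxy)-3-[(E)-3-methylbut-1-en-1-yl]phenyl}-5,7-bis(methoxymethoxy)-6-(3-methylbut-2-en-1-yl)-2H-chromen-4-yl carbonate | C=CCOC(=O)OC1=C(c2ccc(OCOC)c(/C=C/C(C)C)c2OC)COc2cc(OCOC)c(CC=C(C)C)c(OCOC)c21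
F4 | step 11 | racemised 5,7-dihydroxy-3-{4-hydroxy-2-methoxy-3-[(E)-3-methylbut-1-en-1-yl]phenyl}-6-(3-methylbut-2-en-1-yl)chroman-4-one | COc1c(C2COc3cc(O)c(CC=C(C)C)c(O)c3C2=O)ccc(O)c1/C=C/C(C)C
F5 | step 11 | allyl 5,7-bis(allyloxycarbonyloxy)-3-{4-(allyloxycarbonyloxy)-2-methoxy-3-[(E)-3-methylbut-1-en-1-yl]phenyl}-6-(3-methylbut-2-en-1-yl)-2H-chromen-4-yl carbonate | C=CCOC(=O)OC1=C(c2ccc(OC(=O)OCC=C)c(/C=C/C(C)C)c2OC)COc2cc(OC(=O)OCC=C)c(CC=C(C)C)c(OC(=O)OCC=C)c21
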